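Readings and results are simulated from invented constants, noise included.

I had 4 questions to answer about one flask, and I wanted the cheapest reckoning that would answer them.

| setting | violet | flask |
|---|---|---|
| starting complex | 0.40 M | 0.40 M |
| leaving ligand | 2 equiv | 2.00 equiv |
| gas | 62 mM (held) | 62 mM (held) |
| remark | the very flask that is asked about, followed so far |  |
| time |  | 8.0 d |

- violet (time / d: complex with two exchanged / %, starting complex / %): 0.333: 5.3, 77.0; 0.833: 15.7, 56.6; 1.67: 29.8, 35.6; 2.50: 35.1, 24.5; 4.00: 41.5, 18.8; 5.00: 40.0, 15.7

(each reading ± 1 percentage point)

- gamma: at 8.0 d add starting complex, 50.0% of the amount charged, then wait 15 d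
- zeta: at 8.0 d take out 90% of the complex with two exchanged then present, then wait 15 d
- alpha: change nothing and wait 15 d more

* complex with two exchanged, in percent of the starting complex first charged, at 8.0 d
* what to do for the largest gain in complex with two exchanged; "none" if nothing gains more than 2 percentage points (gamma / zeta / alpha / none)
* complex with two exchanged present, with what was taken out counted in, in percent of the starting complex first charged, after zeta
* complex with two exchanged present, with what was taken out counted in, in percent of the starting complex first charged, after alpha

- complex with two exchanged that was removed still counts
- at the start none of the gas is in solution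
- additions bring no volume worth counting

Complex with two exchanged read 41.5% at 4.00 d and 40.0% at 5.00 d, a gap of 1.5 percentage points against a scatter of 1 point. I therefore took the violet run as levelled, averaged those two rows, and booked each charged mole of starting complex, with the starting complex as the unit:

starting complex: 17.2%
complex with two exchanged: 40.8%
complex with one exchanged, by difference: 42.0%
leaving ligand set free: 1.24
free leaving ligand, the bath: 3.24

With the gas held, I treated each exchange as an equilibrium against the bath. My plateau number, an apparent equilibrium constant, is the ratio of complex with two exchanged to starting complex, times the bath squared: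

24.7

I expected about 40.8% at 8.0 d and again after alpha. If the shares held, zeta would take out 36.7% and rebuild to 62.5%, while gamma would reach 61.1%.

The correction is the bath's growth, which by my plateau number lowers the ratio. I reckoned that growth at 0.281 of the charge for zeta and 0.618 for gamma, more for gamma, so I chose zeta.

The forecast gave 42.5%, 62.5% for zeta and 43% for alpha, and it chose zeta, saying “Waiting changes nothing”. Its value at 8.0 d stood above my 40.8%, and it put gamma at 57%, where my uncorrected figure was 61.1%.

The flask gave 42.3%, 64.0% after zeta and 42.4% after alpha, and zeta gained 22 points against 17 points for gamma.

    complex with two exchanged + incoming ligand ⇌ leaving ligand + complex with three exchanged (K = 5.30, k = 0.00830 M⁻¹ min⁻¹)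
    complex with three exchanged + incoming ligand ⇌ leaving ligand + complex with four exchanged (K = 14.0, k = 0.280 M⁻¹ min⁻¹)
    starting complex + incoming ligand ⇌ leaving ligand + complex with one exchanged (K = 35.0, k = 0.0800 M⁻¹ min⁻¹)
    gas ⇌ incoming ligand, rate k4*(csat - [incoming ligand]) (kL = 0.00450 min⁻¹)
    complex with one exchanged + incoming ligand ⇌ leaving ligand + complex with two exchanged (K = 39.0, k = 0.210 M⁻¹ min⁻¹)

Beside starting complex and complex with two exchanged, the flask at 8.00 d held complex with one exchanged, 25.4%, complex with three exchanged, 9.56%, and complex with four exchanged, 5.71%. Set against the flask's bath at that time, my plateau number, itself a reading, gives a ratio of 1.89, where 2.49 stood. For the neighbour flask charged at 0.68 M, with the number scaled by the square of the ratio of the two charges, it gives 0.844, where 1.09 stood at 8.00 d.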